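**Plan**
- Rings are lettered A (2,4,6-trihydroxyphenoxy end) to J (3,4,5-trihydroxyphenoxy end). In rings C, E, G and I, C1 bears the ether to the preceding ring, C2 the only hydrogen, C3–C5 hydroxyls and C6 the ether to the next ring.
- Retrosynthesis: first the 26 O–methyl bonds; then the ethers A–B, C–D, E–F, G–H and I–J (hindered phenol oxygen to an unhindered aryl bromide); then three bonds of ring E itself (C2–C3, C1–C6, C5–C6). The ethers B–C, F–G and H–I come ready-made in one bromo aldehyde block 4, whose formyl group is a latent C6 hydroxyl.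
- Feature used: ring E has oxygen on C1 and C3–C6 and hydrogen only on C2. The C6 oxygen is para to the C3 oxygen and ortho to the ring D ether at C1, which is the pattern a chromium carbene benzannulation gives from an alkenyl(methoxy)carbene, a terminal ynol ether and CO.
- Forward: block 4 (two steps) is joined to ring A, then ring D is added to give the A–D phenol. Its ethynyl ether is benzannulated to create ring E. Two more rounds of block 4 add rings F–G and H–I, ring J closes the chain and BBr3 frees all hydroxyls.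
- Stereochemistry: the target is achiral and has no stereocentre; the double-bond geometries of 13 and 18 vanish on aromatisation.

Key step: step 11

Remark: 5-fluoro-1,2,3-trimethoxybenzene 1 and (Z)-1,2-dimethoxyethene 14 are treated as catalogue chemicals; the free polyphenol is assumed to need handling under argon.

**Route**

Step 1
Reactants: 1 5-fluoro-1,2,3-trimethoxybenzene
Product: 2 6-fluoro-2,3,4-trimethoxybenzaldehyde
Conditions: Cl2CHOMe, TiCl4, CH2Cl2, −10 to 0 °C; then H2O
Reagents that add atoms: dichloromethyl methyl ether, COC(Cl)Cl; water, O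
Why: Rieche formylation (electrophilic aromatic substitution); the two free positions of 1 are equivalent, each para to one methoxy group and ortho to another, so a single aldehyde should form.

Step 2
Reactants: 2 6-fluoro-2,3,4-trimethoxybenzaldehyde; 3 4-bromo-2,6-dimethoxyphenol
Product: 4 6-(4-bromo-2,6-dimethoxyphenoxy)-2,3,4-trimethoxybenzaldehyde (bromo aldehyde block)
Conditions: Cs2CO3, DMSO, 120 °C
Reagents that add atoms: none
Why: Nucleophilic aromatic substitution (SNAr) of the fluoride ortho to the formyl group by the phenoxide of 3; the aryl bromide is inert without copper, so the hindered B–C type ether forms with the bromine handle intact.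

Step 3
Reactants: 4 bromo aldehyde block; 5 2,4,6-trimethoxyphenol
Product: 6 A–C trimer aldehyde (formyl on C6 of ring C; all oxygens methylated)
Conditions: CuI (10 mol%), picolinic acid (20 mol%), K3PO4, DMSO, 90 °C, argon
Reagents that add atoms: none
Why: Copper-catalysed Ullmann diaryl ether synthesis; the picolinic acid system is established for 2,6-disubstituted phenols, the bromide of 4 has two free ortho positions and the hindered aldehyde is a spectator.

Step 4
Reactants: 6 A–C trimer aldehyde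
Product: 8 A–C trimer phenol (free hydroxyl on C6 of ring C), via aryl formate 7 (not isolated)
Conditions: mCPBA, CH2Cl2, 0 °C to rt; then Et3N, MeOH, rt
Reagents that add atoms: mCPBA, OOC(=O)c1cccc(Cl)c1
Why: Baeyer–Villiger oxidation with aryl migration (Dakin-type) of an electron-rich benzaldehyde flanked by two oxygen substituents, then methanolysis of the labile formate, turns the formyl group into the ring C hydroxyl.

Step 5
Reactants: 3 4-bromo-2,6-dimethoxyphenol
Product: 9 2-(benzyloxy)-5-bromo-1,3-dimethoxybenzene (ring D unit)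
Conditions: BnBr, K2CO3, DMF, rt
Reagents that add atoms: benzyl bromide, BrCc1ccccc1
Why: Williamson etherification masks the future ring D hydroxyl and keeps the bromide for coupling.

Step 6
Reactants: 8 A–C trimer phenol; 9 2-(benzyloxy)-5-bromo-1,3-dimethoxybenzene
Product: 10 A–D tetramer benzyl ether (benzyloxy on C4 of ring D)
Conditions: CuI (10 mol%), picolinic acid (20 mol%), K3PO4, DMSO, 90 °C, argon
Reagents that add atoms: none
Why: Ullmann diaryl ether synthesis as in step 3, joining the hindered ring C phenol to the unhindered bromide of 9.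

Step 7
Reactants: 10 A–D tetramer benzyl ether
Product: 11 A–D tetramer phenol (free hydroxyl on C4 of ring D)
Conditions: H2 (1 atm), 10% Pd/C, EtOAc–MeOH, rt
Reagents that add atoms: none
Why: Hydrogenolysis of the benzyl ether over Pd/C leaves diaryl and methyl ethers untouched, and no halogen is left in the molecule.

Step 8
Reactants: 11 A–D tetramer phenol; 12 trichloroethylene
Product: 13 A–D tetramer (E)-1,2-dichlorovinyl ether
Conditions: K2CO3, DMF, 70 °C
Reagents that add atoms: none
Why: Anti addition of the phenoxide to dichloroacetylene formed in situ from trichloroethylene gives the (E)-1,2-dichlorovinyl aryl ether, the standard precursor of aryl ynol ethers.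

Step 9
Reactants: 14 (Z)-1,2-dimethoxyethene; 15 chromium hexacarbonyl Cr(CO)6
Product: 18 pentacarbonyl[(Z)-1,2-dimethoxyvinyl(methoxy)carbene]chromium, via vinyllithium 16 (not isolated), via lithium acylchromate 17 (not isolated)
Conditions: t-BuLi, THF, −78 to −40 °C; Cr(CO)6, THF, −78 to 0 °C; MeOTf, CH2Cl2, 0 °C
Reagents that add atoms: methyl triflate, COS(=O)(=O)C(F)(F)F
Why: α-Lithiation of the enol ether with retention of geometry (as for methyl vinyl ether and 2,3-dihydro-1,4-dioxine), addition to a carbonyl ligand and O-methylation of the acyl chromate is the classical Fischer carbene synthesis.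

Step 10
Reactants: 13 A–D tetramer (E)-1,2-dichlorovinyl ether
Product: 21 A–D tetramer ethynyl ether (ethynyloxy on C4 of ring D), via chloroethynyl ether 19 (not isolated), via lithium acetylide 20 (not isolated)
Conditions: n-BuLi (2.2 equiv), THF, −78 to −40 °C; then H2O, −78 °C; used at once
Reagents that add atoms: none
Why: Dehydrochlorination to the chloroalkyne, chlorine–lithium exchange and protonation is the standard conversion of aryl dichlorovinyl ethers into terminal ynol ethers, and at −78 °C it should outrun ortho-lithiation of the methoxyarenes.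

Step 11
Reactants: 21 A–D tetramer ethynyl ether; 18 pentacarbonyl[(Z)-1,2-dimethoxyvinyl(methoxy)carbene]chromium
Product: 23 A–E pentamer phenol (free hydroxyl on C6 of ring E; all other oxygens methylated), via tricarbonylchromium arene complex 22 (not isolated)
Conditions: THF, 50 °C, argon (21 added slowly to 2 equiv of 18); then air, MeCN, rt
Reagents that add atoms: none
Why: Proposed new method: thermal loss of one CO from 18 opens a site for 21, which inserts into the Cr=C bond with its CH terminus bonding to the carbene carbon (C2–C3), so that the aryloxy-bearing carbon becomes the new oxygen-stabilised carbene carbon; CO insertion there (C1–C6) gives a chromium-bound dienylketene, and bond formation between the ketene carbon and the methoxy-bearing vinyl terminus (C5–C6) followed by enolisation gives the phenol. The closest known reaction type is the Dötz benzannulation of alkenyl(alkoxy)carbene chromium complexes (for example dihydropyranyl complexes) with terminal alkynes, which has not been described for aryl ethynyl ethers or for a 1,2-dialkoxyvinyl carbene. Ring E is the only ring closed, by disrotatory 6π-electrocyclisation of the η4-vinylketene to a six-membered dienone, and no stereocentre is formed. The step needs one orientation of alkyne insertion, and both the steric rule for terminal alkynes (substituted carbon next to the carbonyl-derived carbon) and the donor polarisation of the ynol ether (nucleophilic CH terminus attacks the electrophilic carbene carbon) point to it. Slow addition of 21 to excess 18 disfavours double alkyne insertion, and the β-hydrogen cis to the carbene carbon in the (Z)-vinyl group leaves the closing terminus unhindered. Air is chosen for decomplexation because stronger oxidants would turn the para-methoxyphenol into a quinone.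

Step 12
Reactants: 23 A–E pentamer phenol; 4 bromo aldehyde block
Product: 24 A–G heptamer aldehyde (formyl on C6 of ring G)
Conditions: CuI (20 mol%), picolinic acid (40 mol%), K3PO4, DMSO, 100 °C, argon
Reagents that add atoms: none
Why: Ullmann diaryl ether synthesis as in step 3; the ring E phenol, flanked by the ring D ether and a methoxy group, is of the same hindered type as 8 and meets the unhindered bromide of 4.

Step 13
Reactants: 24 A–G heptamer aldehyde
Product: 26 A–G heptamer phenol (free hydroxyl on C6 of ring G), via aryl formate 25 (not isolated)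
Conditions: mCPBA, CH2Cl2, 0 °C to rt; then Et3N, MeOH, rt
Reagents that add atoms: mCPBA, OOC(=O)c1cccc(Cl)c1
Why: Baeyer–Villiger oxidation and formate methanolysis as in step 4 unmask the ring G hydroxyl.

Step 14
Reactants: 26 A–G heptamer phenol; 4 bromo aldehyde block
Product: 27 A–I nonamer aldehyde (formyl on C6 of ring I)
Conditions: CuI (20 mol%), picolinic acid (40 mol%), K3PO4, DMSO, 100 °C, argon
Reagents that add atoms: none
Why: Ullmann diaryl ether synthesis as in step 12 forms the G–H ether and brings in rings H and I.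

Step 15
Reactants: 27 A–I nonamer aldehyde
Product: 29 A–I nonamer phenol (free hydroxyl on C6 of ring I), via aryl formate 28 (not isolated)
Conditions: mCPBA, CH2Cl2, 0 °C to rt; then Et3N, MeOH, rt
Reagents that add atoms: mCPBA, OOC(=O)c1cccc(Cl)c1
Why: Baeyer–Villiger oxidation and formate methanolysis as in step 4 unmask the ring I hydroxyl.

Step 16
Reactants: 29 A–I nonamer phenol; 30 5-bromo-1,2,3-trimethoxybenzene
Product: 31 permethylated A–J decamer (26 methyl ethers)
Conditions: CuI (20 mol%), picolinic acid (40 mol%), K3PO4, DMSO, 100 °C, argon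
Reagents that add atoms: none
Why: Ullmann diaryl ether synthesis as in step 12 attaches ring J through its unhindered bromide.

Step 17
Reactants: 31 permethylated A–J decamer
Product: 32 CNP0255890.0 (free A–J decamer with 26 hydroxyls)
Conditions: BBr3 (excess), CH2Cl2, −78 °C to rt, argon; then MeOH, H2O; Sephadex LH-20
Reagents that add atoms: none
Why: Lewis acid cleavage of aryl methyl ethers with BBr3; diaryl ethers resist the reagent, so only the O–methyl bonds are cut.

**Compound list**

1 | 5-fluoro-1,2,3-trimethoxybenzene | COc1cc(F)cc(OC)c1OC | starting material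
2 | 6-fluoro-2,3,4-trimethoxybenzaldehyde | COc1cc(F)c(C=O)c(OC)c1OC | intermediate
3 | 4-bromo-2,6-dimethoxyphenol | COc1cc(Br)cc(OC)c1O | starting material
4 | 6-(4-bromo-2,6-dimethoxyphenoxy)-2,3,4-trimethoxybenzaldehyde (bromo aldehyde block) | COc1cc(Br)cc(OC)c1Oc1cc(OC)c(OC)c(OC)c1C=O | intermediate
5 | 2,4,6-trimethoxyphenol | COc1cc(OC)c(O)c(OC)c1 | starting material
6 | A–C trimer aldehyde, formyl on C6 of ring C | COc1cc(OC)c(Oc2cc(OC)c(Oc3cc(OC)c(OC)c(OC)c3C=O)c(OC)c2)c(OC)c1 | intermediate
7 | A–C trimer aryl formate (formyloxy on C6 of ring C) | COc1cc(OC)c(Oc2cc(OC)c(Oc3cc(OC)c(OC)c(OC)c3OC=O)c(OC)c2)c(OC)c1 | intermediate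
8 | A–C trimer phenol, hydroxyl on C6 of ring C | COc1cc(OC)c(Oc2cc(OC)c(Oc3cc(OC)c(OC)c(OC)c3O)c(OC)c2)c(OC)c1 | intermediate
9 | 2-(benzyloxy)-5-bromo-1,3-dimethoxybenzene | COc1cc(Br)cc(OC)c1OCc1ccccc1 | intermediate
10 | A–D tetramer benzyl ether, benzyloxy on C4 of ring D | COc1cc(OC)c(Oc2cc(OC)c(Oc3cc(OC)c(OC)c(OC)c3Oc3cc(OC)c(OCc4ccccc4)c(OC)c3)c(OC)c2)c(OC)c1 | intermediate
11 | A–D tetramer phenol, hydroxyl on C4 of ring D | COc1cc(OC)c(Oc2cc(OC)c(Oc3cc(OC)c(OC)c(OC)c3Oc3cc(OC)c(O)c(OC)c3)c(OC)c2)c(OC)c1 | intermediate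
12 | trichloroethylene | ClC=C(Cl)Cl | starting material
13 | A–D tetramer (E)-1,2-dichlorovinyl ether | COc1cc(OC)c(Oc2cc(OC)c(Oc3cc(OC)c(OC)c(OC)c3Oc3cc(OC)c(O/C(Cl)=C\Cl)c(OC)c3)c(OC)c2)c(OC)c1 | intermediate
14 | (Z)-1,2-dimethoxyethene | CO/C=C\OC | starting material
15 | chromium hexacarbonyl Cr(CO)6 | O=C=[Cr](=C=O)(=C=O)(=C=O)(=C=O)=C=O | starting material
16 | (Z)-1,2-dimethoxyvinyllithium | CO/C=C(\OC)[Li] | intermediate
17 | lithium pentacarbonyl[(Z)-2,3-dimethoxyacryloyl]chromate (drawn in its oxycarbene form) | CO/C=C(\OC)C(O[Li])=[Cr](=C=O)(=C=O)(=C=O)(=C=O)=C=O | intermediate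
18 | pentacarbonyl[(Z)-1,2-dimethoxyvinyl(methoxy)carbene]chromium | CO/C=C(\OC)C(OC)=[Cr](=C=O)(=C=O)(=C=O)(=C=O)=C=O | intermediate
19 | A–D tetramer chloroethynyl ether | COc1cc(OC)c(Oc2cc(OC)c(Oc3cc(OC)c(OC)c(OC)c3Oc3cc(OC)c(OC#CCl)c(OC)c3)c(OC)c2)c(OC)c1 | intermediate
20 | A–D tetramer lithium (aryloxy)acetylide | COc1cc(OC)c(Oc2cc(OC)c(Oc3cc(OC)c(OC)c(OC)c3Oc3cc(OC)c(OC#C[Li])c(OC)c3)c(OC)c2)c(OC)c1 | intermediate
21 | A–D tetramer ethynyl ether, ethynyloxy on C4 of ring D | COc1cc(OC)c(Oc2cc(OC)c(Oc3cc(OC)c(OC)c(OC)c3Oc3cc(OC)c(OC#C)c(OC)c3)c(OC)c2)c(OC)c1 | intermediate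
22 | tricarbonyl(η6-ring E)chromium complex of 23 (π-bound metal fragment written as a separate component) | COc1cc(OC)c(Oc2cc(OC)c(Oc3cc(OC)c(OC)c(OC)c3Oc3cc(OC)c(Oc4cc(OC)c(OC)c(OC)c4O)c(OC)c3)c(OC)c2)c(OC)c1.O=C=[Cr](=C=O)=C=O | intermediate
23 | A–E pentamer phenol, hydroxyl on C6 of ring E | COc1cc(OC)c(Oc2cc(OC)c(Oc3cc(OC)c(OC)c(OC)c3Oc3cc(OC)c(Oc4cc(OC)c(OC)c(OC)c4O)c(OC)c3)c(OC)c2)c(OC)c1 | intermediate
24 | A–G heptamer aldehyde, formyl on C6 of ring G | COc1cc(OC)c(Oc2cc(OC)c(Oc3cc(OC)c(OC)c(OC)c3Oc3cc(OC)c(Oc4cc(OC)c(OC)c(OC)c4Oc4cc(OC)c(Oc5cc(OC)c(OC)c(OC)c5C=O)c(OC)c4)c(OC)c3)c(OC)c2)c(OC)c1 | intermediate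
25 | A–G heptamer aryl formate | COc1cc(OC)c(Oc2cc(OC)c(Oc3cc(OC)c(OC)c(OC)c3Oc3cc(OC)c(Oc4cc(OC)c(OC)c(OC)c4Oc4cc(OC)c(Oc5cc(OC)c(OC)c(OC)c5OC=O)c(OC)c4)c(OC)c3)c(OC)c2)c(OC)c1 | intermediate
26 | A–G heptamer phenol, hydroxyl on C6 of ring G | COc1cc(OC)c(Oc2cc(OC)c(Oc3cc(OC)c(OC)c(OC)c3Oc3cc(OC)c(Oc4cc(OC)c(OC)c(OC)c4Oc4cc(OC)c(Oc5cc(OC)c(OC)c(OC)c5O)c(OC)c4)c(OC)c3)c(OC)c2)c(OC)c1 | intermediate
27 | A–I nonamer aldehyde, formyl on C6 of ring I | COc1cc(OC)c(Oc2cc(OC)c(Oc3cc(OC)c(OC)c(OC)c3Oc3cc(OC)c(Oc4cc(OC)c(OC)c(OC)c4Oc4cc(OC)c(Oc5cc(OC)c(OC)c(OC)c5Oc5cc(OC)c(Oc6cc(OC)c(OC)c(OC)c6C=O)c(OC)c5)c(OC)c4)c(OC)c3)c(OC)c2)c(OC)c1 | intermediate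
28 | A–I nonamer aryl formate | COc1cc(OC)c(Oc2cc(OC)c(Oc3cc(OC)c(OC)c(OC)c3Oc3cc(OC)c(Oc4cc(OC)c(OC)c(OC)c4Oc4cc(OC)c(Oc5cc(OC)c(OC)c(OC)c5Oc5cc(OC)c(Oc6cc(OC)c(OC)c(OC)c6OC=O)c(OC)c5)c(OC)c4)c(OC)c3)c(OC)c2)c(OC)c1 | intermediate
29 | A–I nonamer phenol, hydroxyl on C6 of ring I | COc1cc(OC)c(Oc2cc(OC)c(Oc3cc(OC)c(OC)c(OC)c3Oc3cc(OC)c(Oc4cc(OC)c(OC)c(OC)c4Oc4cc(OC)c(Oc5cc(OC)c(OC)c(OC)c5Oc5cc(OC)c(Oc6cc(OC)c(OC)c(OC)c6O)c(OC)c5)c(OC)c4)c(OC)c3)c(OC)c2)c(OC)c1 | intermediate
30 | 5-bromo-1,2,3-trimethoxybenzene | COc1cc(Br)cc(OC)c1OC | starting material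
31 | permethylated A–J decamer | COc1cc(OC)c(Oc2cc(OC)c(Oc3cc(OC)c(OC)c(OC)c3Oc3cc(OC)c(Oc4cc(OC)c(OC)c(OC)c4Oc4cc(OC)c(Oc5cc(OC)c(OC)c(OC)c5Oc5cc(OC)c(Oc6cc(OC)c(OC)c(OC)c6Oc6cc(OC)c(OC)c(OC)c6)c(OC)c5)c(OC)c4)c(OC)c3)c(OC)c2)c(OC)c1 | intermediate
32 | CNP0255890.0 | Oc1cc(O)c(Oc2cc(O)c(Oc3cc(O)c(O)c(O)c3Oc3cc(O)c(Oc4cc(O)c(O)c(O)c4Oc4cc(O)c(Oc5cc(O)c(O)c(O)c5Oc5cc(O)c(Oc6cc(O)c(O)c(O)c6Oc6cc(O)c(O)c(O)c6)c(O)c5)c(O)c4)c(O)c3)c(O)c2)c(O)c1 | target

**Step count**

Total steps: 17. Longest linear sequence: 15 steps (1–4, 6–8, 10–17).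

**Steps most likely to fail**

Step 11. The alkyne insertion may stop at the oxygen-stabilised vinylcarbene, divert to cyclobutenone or furan formation without ring closure, or take the reverse orientation; the ynol ether may also oligomerise before it meets the carbene complex. The fallback builds ring E from a preformed arene by known chemistry. It sets out from phenol 11, whose phenoxide displaces the fluoride of 2 (Cs2CO3, DMSO, 120 °C, SNAr as in step 2) to give the A–E pentamer aldehyde F1. mCPBA in CH2Cl2 then gives the A–E pentamer aryl formate F2 by Baeyer–Villiger oxidation, and Et3N in MeOH returns to the route at 23.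

Step 10. The terminal aryloxyacetylene may hydrate or oligomerise during quench and concentration, and excess n-BuLi may ortho-lithiate the methoxyarenes. The fallback sets out from 13 and does not protonate the lithium acetylide 20 but silylates it with iPr3SiCl to give the A–D tetramer (triisopropylsilyl)ethynyl ether F3, which can be purified and stored. Bu4NF buffered with AcOH in THF at −20 °C then releases 21 as a solution that goes straight into step 11, so the terminal alkyne is never stored or concentrated.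

Step 17. Cleavage of the 26 methyl ethers may stall as polyborate intermediates precipitate, and the liberated polyphenol may oxidise in air during isolation. The fallback sets out from 31: after BBr3 the crude product is acetylated at once (Ac2O, pyridine) to the hexacosaacetate of the target F4, which is stable and can be purified on silica and resubmitted if methyl ethers remain. Catalytic NaOMe in degassed MeOH at 0 °C followed by an acidic resin then returns to the route at 32.

**Further compounds**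

F1 | step 11 | A–E pentamer aldehyde, formyl on C6 of ring E | COc1cc(OC)c(Oc2cc(OC)c(Oc3cc(OC)c(OC)c(OC)c3Oc3cc(OC)c(Oc4cc(OC)c(OC)c(OC)c4C=O)c(OC)c3)c(OC)c2)c(OC)c1
F2 | step 11 | A–E pentamer aryl formate | COc1cc(OC)c(Oc2cc(OC)c(Oc3cc(OC)c(OC)c(OC)c3Oc3cc(OC)c(Oc4cc(OC)c(OC)c(OC)c4OC=O)c(OC)c3)c(OC)c2)c(OC)c1
F3 | step 10 | A–D tetramer (triisopropylsilyl)ethynyl ether | COc1cc(OC)c(Oc2cc(OC)c(Oc3cc(OC)c(OC)c(OC)c3Oc3cc(OC)c(OC#C[Si](C(C)C)(C(C)C)C(C)C)c(OC)c3)c(OC)c2)c(OC)c1
F4 | step 17 | hexacosaacetate of the target | CC(=O)Oc1cc(OC(C)=O)c(Oc2cc(OC(C)=O)c(Oc3cc(OC(C)=O)c(OC(C)=O)c(OC(C)=O)c3Oc3cc(OC(C)=O)c(Oc4cc(OC(C)=O)c(OC(C)=O)c(OC(C)=O)c4Oc4cc(OC(C)=O)c(Oc5cc(OC(C)=O)c(OC(C)=O)c(OC(C)=O)c5Oc5cc(OC(C)=O)c(Oc6cc(OC(C)=O)c(OC(C)=O)c(OC(C)=O)c6Oc6cc(OC(C)=O)c(OC(C)=O)c(OC(C)=O)c6)c(OC(C)=O)c5)c(OC(C)=O)c4)c(OC(C)=O)c3)c(OC(C)=O)c2)c(OC(C)=O)c1
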